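## The problem

The target 12 is a flavonol: a benzene ring A fused to a 4-pyranone ring C, with the 4-methoxyphenyl ring B on C2, a hydroxyl on C3, a free hydroxyl on C5 and a prenyl ether on C7. It has no stereocenter, so the task is ring construction, the placing of three different oxygen substituents (O1, O5, O7) on a phloroglucinol-type ring A, and protecting-group compatibility. The prenyl ether limits the chemistry throughout: it does not survive hydrogenolysis, strong Brønsted or Lewis acids, quinone oxidants or electrophilic oxidants of the trisubstituted alkene, and it rearranges on strong heating. The 3-hydroxy-4-pyranone is an electron-rich, chelating enol that is easily over-oxidised, and the aryl methyl ether must not meet demethylating reagents. The enabling feature is that C3 and C4 of ring C are adjacent oxidised carbons. In the dihydro form (a 3-hydroxychroman-4-one) they are a carbinol and a ketone, which is what results when two aldehyde carbons are joined with the polarity of one inverted. C4 is then the formyl carbon of a salicylaldehyde-type ring A, and C3 the formyl carbon of an aryl(aryloxy)acetaldehyde already tied to ring A through O1–C2. The stereocenters such a ketol carries at C2 and C3 vanish on oxidation to the aromatic pyranone, and the mirror symmetry of a 2,6-dihydroxybenzaldehyde lets O1 and O5 be told apart without a regiochemical question.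

## Retrosynthesis

**O5–Si.** The last operation is the unmasking of O5, so 12 is traced to its 5-O-tert-butyldimethylsilyl ether 11. A silyl ether is preferred to a benzyl, methyl or methoxymethyl ether because fluoride leaves the prenyl ether, the aryl methyl ether and the enol untouched, whereas hydrogenolysis, boron halides or acid would not. The forward step only has to be buffered so that the acidic flavonol is not held in strongly basic fluoride.

**Oxidation level at C3.** Flavonol 11 is the enol tautomer of the chromane-3,4-dione 10, and 10 is the oxidation product of ketol 9. Raising C3 from carbinol to ketone is chosen over dehydrogenation across C2–C3 with a quinone or a halogen, both of which endanger the prenyl group. Ketol 9 carries two stereocenters that do not matter, since tautomerisation of 10 removes both. The forward reaction must be a mild alcohol oxidation that stops after one equivalent.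

**C3–C4 (key disconnection).** Cutting the bond between the carbinol and the ketone of 9 opens ring C to the dialdehyde 8, in which C4 is an aryl aldehyde and C3 an aliphatic aldehyde held six atoms apart by the O1–C2 ether. The classical neighbours of this cut break O1–C2 and close ring C by oxidative cyclisation of an open-chain enone; with oxygen at C5 that closure tends toward the five-membered ring. The C3–C4 cut instead uses the 1,2-dioxygen pattern itself and leaves a precursor with no ring C and one irrelevant stereocenter. The forward reaction is a carbene-catalysed intramolecular crossed benzoin. It must form the C–C bond faster than the α-aryloxy aldehyde is lost by enolisation or by expulsion of the aryloxide.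

**Redox adjustment.** Dialdehyde 8 is traced through diol 7 to the aldehyde ester 6. No hydride reduces an ester in preference to an aryl aldehyde, so both carbonyls are taken down to the carbinols and both are brought back up. This costs two steps but uses only routine reactions and lets the aliphatic carbon enter as a stable ester.

**O5–Si and O1–C2.** Silyl ether 6 comes from phenol 5, and 5 from the symmetric diphenol 3 and the benzylic bromo ester 4. Cutting O1–C2 at an activated benzylic α-bromo ester brings in C2, C3 and ring B as one commercial piece. The forward alkylation must stop at the monoether, which the hydrogen bond of the remaining hydroxyl to the formyl group supports.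

**O7–C(prenyl).** Diphenol 3 comes from 2,4,6-trihydroxybenzaldehyde 1 and prenyl bromide 2. The 4-hydroxyl is the only one not hydrogen-bonded to the formyl group and is the most acidic, so one equivalent of weak base should direct alkylation there.

## Roads not taken

**Alternative 1:** The cut removes C3 as a one-carbon unit by breaking both C3–C4 and C2=C3. This leaves the acid chloride A1 (2,6-bis(4-methoxybenzoyloxy)-4-(3-methylbut-2-enyloxy)benzoyl chloride) and the oxygen-bearing ylide A2 ([2-(trimethylsilyl)ethoxy]methylenetriphenylphosphorane). In the forward sense A2 is C-acylated by A1, and the keto-stabilised ylide carbon then olefinates one of the two flanking aryl ester carbonyls in an intramolecular Wittig reaction. The product is A3 (5-(4-methoxybenzoyloxy)-2-(4-methoxyphenyl)-7-(3-methylbut-2-enyloxy)-3-[2-(trimethylsilyl)ethoxy]chromen-4-one), from which fluoride and mild base would free O3 and O5.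
- Merits: both ring C bonds form in one flask and the aromatic pyranone arises directly at the right oxidation level. There is no ketol, no oxidation step and no reduce–reoxidise detour. The two ester groups of A1 are equivalent, and the end-game reagents suit the prenyl ether.
- Weak points: A1 is a crowded, electron-rich 2,6-diacyloxybenzoyl chloride. The parent salicylic acid is prone to decarboxylation, and its conversion to the chloride liberates HCl next to a prenyl ether. A2 is a non-stabilised ylide that needs strong base and is consumed twice, once as nucleophile and once as base. Olefination of an electron-rich aroyl ester by a stabilised ylide is slow and normally needs prolonged heating.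
- Comparison: in redox economy and in freedom from a chemoselectivity question this road is better than the chosen one. The chosen plan offers a catalytic, room-temperature ring closure, a commercial ring A aldehyde that already has the right carbon oxidation level, and no acid chloride on a phloroglucinol nucleus.

**Alternative 2:** The cut breaks C2–C3 and O1–C8a and takes ring A from the trifluorophenyl ketone A4 (2-(methoxymethoxy)-1-(2,4,6-trifluorophenyl)ethanone). The magnesium enolate of A4 (MgBr2, i-Pr2NEt) is C-acylated by A5 (4-methoxybenzoyl chloride). The diketone enolate oxygen then displaces an ortho fluoride to give A6 (5,7-difluoro-3-(methoxymethoxy)-2-(4-methoxyphenyl)chromen-4-one).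
- Merits: enolate acylation and nucleophilic aromatic substitution ortho to a carbonyl are among the most dependable bond formations available. No sensitive aldehyde appears, and C3 carries its oxygen from the start.
- Weak points: A6 still has two fluorides where the target needs a prenyl ether and a free hydroxyl. Two further substitutions must distinguish C7 from C5, the second on a ring deactivated by the first, and the hydroxyl needs a hydroxide surrogate with its own deprotection. The methoxymethyl ether on O3 comes off only with acid, which is the condition the prenyl ether tolerates least.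
- Comparison: the ring closure is more certain than a benzoin closure. The chosen plan has all three ring A oxygens in place and differentiated after two steps, ends with fluoride instead of acid, and is several steps shorter.

**Alternative 3:** The cut breaks O1–C8a, C4–C4a and O1–C2. Fluoride (CsF) converts the silyl triflate A7 (3,5-bis(benzyloxy)-2-(trimethylsilyl)phenyl trifluoromethanesulfonate) into the aryne A8 (3,5-bis(benzyloxy)benzyne). The carboxylate of A9 (3-(4-methoxyphenyl)propiolic acid) adds to A8 at the carbon remote from the neighbouring benzyloxy group, the aryl anion takes over the acyl group, and the resulting phenoxide closes onto the ynone. The product is A10 (5,7-bis(benzyloxy)-2-(4-methoxyphenyl)chromen-4-one).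
- Merits: three bonds form in one operation from two fragments. The regiochemistry is set by the alkoxy group next to the aryne, and the result is fully aromatic.
- Weak points: A10 has hydrogen at C3, so the flavonol oxygen would have to be introduced afterwards by metalation or by epoxidation chemistry that a prenyl alkene does not tolerate. The benzyl ethers call for hydrogenolysis, which forces the prenyl group to be attached last by selective alkylation of a trihydroxy compound. A7 itself takes several steps to prepare.
- Comparison: in bonds formed per step this road is the most convergent of the four. It delivers the wrong oxidation level at C3 and the wrong protecting groups for a prenyl ether target, whereas the chosen plan creates the C3 oxygen in the bond-forming step and carries the prenyl ether from step 1.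

Key step: step 6

Assumption: methyl 2-bromo-2-(4-methoxyphenyl)acetate (4) is taken as a purchasable racemic reagent; its configuration is irrelevant because the carbon it delivers becomes the sp2 carbon C2 of the target, which has no stereocenter. Carbene-bound species of the catalytic cycle in step 6 are transient and are described in words only.

## Route

Step 1
Reactants: 1 2,4,6-trihydroxybenzaldehyde; 2 prenyl bromide (1-bromo-3-methylbut-2-ene)
Product: 3 2,6-dihydroxy-4-(3-methylbut-2-enyloxy)benzaldehyde
Conditions: 2 (1.0 equiv), K2CO3 (1.0 equiv), acetone, 0 °C to rt
Reagents that add atoms: none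
Why: Williamson ether synthesis; the 4-hydroxyl is the only one not hydrogen-bonded to the formyl group and is the most acidic (para to the carbonyl), so one equivalent of weak base should form that phenoxide selectively and alkylate it on oxygen.

Step 2
Reactants: 3 2,6-dihydroxy-4-(3-methylbut-2-enyloxy)benzaldehyde; 4 methyl 2-bromo-2-(4-methoxyphenyl)acetate (racemic)
Product: 5 methyl 2-[2-formyl-3-hydroxy-5-(3-methylbut-2-enyloxy)phenoxy]-2-(4-methoxyphenyl)acetate (racemic)
Conditions: 4 (1.0 equiv), K2CO3 (1.1 equiv), DMF, 0 °C to rt
Reagents that add atoms: none
Why: Williamson etherification with an activated benzylic α-bromo ester; the two ortho hydroxyls are equivalent by symmetry, and after the first alkylation the remaining one stays hydrogen-bonded to the formyl oxygen, which should hold the reaction at the monoether. The stereocenter (future C2) forms racemic and is erased at step 7.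

Step 3
Reactants: 5 methyl 2-[2-formyl-3-hydroxy-5-(3-methylbut-2-enyloxy)phenoxy]-2-(4-methoxyphenyl)acetate
Product: 6 methyl 2-[3-(tert-butyldimethylsilyloxy)-2-formyl-5-(3-methylbut-2-enyloxy)phenoxy]-2-(4-methoxyphenyl)acetate (racemic)
Conditions: TBSCl, imidazole, DMF, rt
Reagents that add atoms: tert-butyldimethylsilyl chloride, CC(C)(C)[Si](C)(C)Cl
Why: Standard silylation of a phenol via the silylimidazolium; it removes the hydrogen bond that would deactivate the aryl aldehyde and quench the carbene in step 6, and the group is later cleaved by fluoride without harm to the prenyl ether.

Step 4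
Reactants: 6 methyl 2-[3-(tert-butyldimethylsilyloxy)-2-formyl-5-(3-methylbut-2-enyloxy)phenoxy]-2-(4-methoxyphenyl)acetate
Product: 7 2-[3-(tert-butyldimethylsilyloxy)-2-(hydroxymethyl)-5-(3-methylbut-2-enyloxy)phenoxy]-2-(4-methoxyphenyl)ethanol (racemic)
Conditions: i-Bu2AlH (5 equiv), CH2Cl2, −78 to −20 °C; MeOH, then aq. KNaC4H4O6; used without chromatography on acidic silica
Reagents that add atoms: none
Why: Hydride reduction of the aldehyde and of the α-aryloxy ester to the two primary alcohols; aluminium alkoxides in a non-coordinating solvent at low temperature are too weakly nucleophilic to pull the silyl group from the neighbouring phenol oxygen, and the prenyl and silyl ethers are inert to the hydride.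

Step 5
Reactants: 7 2-[3-(tert-butyldimethylsilyloxy)-2-(hydroxymethyl)-5-(3-methylbut-2-enyloxy)phenoxy]-2-(4-methoxyphenyl)ethanol
Product: 8 2-(tert-butyldimethylsilyloxy)-6-[1-(4-methoxyphenyl)-2-oxoethoxy]-4-(3-methylbut-2-enyloxy)benzaldehyde (racemic)
Conditions: Dess–Martin periodinane (2.6 equiv), NaHCO3, CH2Cl2, 0 °C to rt; aq. Na2S2O3/NaHCO3; used crude
Reagents that add atoms: none
Why: Dess–Martin oxidation of both primary alcohols under buffered, non-aqueous conditions, which should stop at the aldehydes and spare the prenyl alkene and silyl ether; the only ring a mono-oxidised intermediate could form by lactolisation is seven-membered, so the second oxidation should be faster.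

Step 6
Reactants: 8 2-(tert-butyldimethylsilyloxy)-6-[1-(4-methoxyphenyl)-2-oxoethoxy]-4-(3-methylbut-2-enyloxy)benzaldehyde
Product: 9 5-(tert-butyldimethylsilyloxy)-3-hydroxy-2-(4-methoxyphenyl)-7-(3-methylbut-2-enyloxy)chroman-4-one (mixture of racemic cis and trans diastereomers)
Conditions: 2-(pentafluorophenyl)-6,7-dihydro-5H-pyrrolo[2,1-c][1,2,4]triazol-2-ium tetrafluoroborate (15 mol %), i-Pr2NEt (15 mol %), degassed toluene, rt, Ar
Reagents that add atoms: none
Why: The free carbene released from the triazolium salt by the amine adds to the aryl aldehyde; proton transfer gives the enaminol, an acyl anion equivalent at the future C4, which adds to the aliphatic aldehyde carbon (future C3), and collapse of the adduct releases the carbene and the ketol. The closest known reaction type is the carbene-catalysed intramolecular crossed benzoin of 2-formylaryl ethers bearing a tethered ketone, which gives 3-hydroxychroman-4-ones, together with the carbene-catalysed cyclisation of dialdehydes to six-membered α-ketols; here the acceptor is an aldehyde in place of a ketone. Ring C closes by 6-exo-trig attack of the nucleophilic carbon on the tethered carbonyl group. The new stereocenter at C3 is set without control by an achiral catalyst, and with racemic C2 this should give a mixture of racemic cis and trans diastereomers, all of which converge at step 7. The step needs C–C bond formation to win over expulsion of the aryloxide from an enaminol formed at the aliphatic aldehyde and over base-induced enolisation of that aldehyde. The substrate and catalyst help in three ways: the aliphatic aldehyde is doubly branched at its α-carbon, which disfavours carbene addition there, while the aryl aldehyde gives a conjugated and more readily formed enaminol; the would-be leaving group is an electron-rich phenoxide; and the electron-poor N-pentafluorophenyl triazolium needs only a catalytic amount of a weak amine base. Should the opposite ketol (C3 ketone, C4 carbinol) form, it can equilibrate by retro-benzoin to 9, whose carbonyl is conjugated with ring A, and in any case it would give the same dione 10 at step 7. Oxygen is excluded so that the enaminol is not diverted to the carboxylic acid.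

Step 7
Reactants: 9 5-(tert-butyldimethylsilyloxy)-3-hydroxy-2-(4-methoxyphenyl)-7-(3-methylbut-2-enyloxy)chroman-4-one
Product: 11 5-(tert-butyldimethylsilyloxy)-3-hydroxy-2-(4-methoxyphenyl)-7-(3-methylbut-2-enyloxy)chromen-4-one, via chromane-3,4-dione tautomer 10 (not isolated)
Conditions: Dess–Martin periodinane (1.1 equiv), NaHCO3, CH2Cl2, 0 °C
Reagents that add atoms: none
Why: Dess–Martin oxidation of an α-hydroxy ketone to the 1,2-dione; the C2–H of dione 10 is flanked by a ketone, an aryl group and the ring oxygen, so 10 should enolise at once to the aromatic 4-pyranone, removing both stereocenters. One equivalent at low temperature limits further oxidation of the enol.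

Step 8
Reactants: 11 5-(tert-butyldimethylsilyloxy)-3-hydroxy-2-(4-methoxyphenyl)-7-(3-methylbut-2-enyloxy)chromen-4-one
Product: 12 3,5-dihydroxy-2-(4-methoxyphenyl)-7-(3-methylbut-2-enyloxy)chromen-4-one
Conditions: Bu4NF (1.1 equiv), AcOH (1.1 equiv), THF, 0 °C
Reagents that add atoms: none
Why: Fluoride-induced desilylation of an aryl silyl ether, driven by the Si–F bond and a phenoxide leaving group that sits peri to the C4 carbonyl; acetic acid buffers the medium, and the prenyl ether, methyl ether and enol are inert to fluoride.

## Compound list

1 | 2,4,6-trihydroxybenzaldehyde | O=Cc1c(O)cc(O)cc1O | starting material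
2 | prenyl bromide (1-bromo-3-methylbut-2-ene) | CC(C)=CCBr | starting material
3 | 2,6-dihydroxy-4-(3-methylbut-2-enyloxy)benzaldehyde | O=Cc1c(O)cc(OCC=C(C)C)cc1O | intermediate
4 | methyl 2-bromo-2-(4-methoxyphenyl)acetate (racemic) | COC(=O)C(Br)c1ccc(OC)cc1 | starting material
5 | methyl 2-[2-formyl-3-hydroxy-5-(3-methylbut-2-enyloxy)phenoxy]-2-(4-methoxyphenyl)acetate (racemic) | COC(=O)C(Oc1cc(OCC=C(C)C)cc(O)c1C=O)c1ccc(OC)cc1 | intermediate
6 | methyl 2-[3-(tert-butyldimethylsilyloxy)-2-formyl-5-(3-methylbut-2-enyloxy)phenoxy]-2-(4-methoxyphenyl)acetate (racemic) | COC(=O)C(Oc1cc(OCC=C(C)C)cc(O[Si](C)(C)C(C)(C)C)c1C=O)c1ccc(OC)cc1 | intermediate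
7 | 2-[3-(tert-butyldimethylsilyloxy)-2-(hydroxymethyl)-5-(3-methylbut-2-enyloxy)phenoxy]-2-(4-methoxyphenyl)ethanol (racemic) | OCC(Oc1cc(OCC=C(C)C)cc(O[Si](C)(C)C(C)(C)C)c1CO)c1ccc(OC)cc1 | intermediate
8 | 2-(tert-butyldimethylsilyloxy)-6-[1-(4-methoxyphenyl)-2-oxoethoxy]-4-(3-methylbut-2-enyloxy)benzaldehyde (racemic) | O=CC(Oc1cc(OCC=C(C)C)cc(O[Si](C)(C)C(C)(C)C)c1C=O)c1ccc(OC)cc1 | intermediate
9 | 5-(tert-butyldimethylsilyloxy)-3-hydroxy-2-(4-methoxyphenyl)-7-(3-methylbut-2-enyloxy)chroman-4-one (mixture of racemic diastereomers) | COc1ccc(C2Oc3cc(OCC=C(C)C)cc(O[Si](C)(C)C(C)(C)C)c3C(=O)C2O)cc1 | intermediate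
10 | 5-(tert-butyldimethylsilyloxy)-2-(4-methoxyphenyl)-7-(3-methylbut-2-enyloxy)chromane-3,4-dione (racemic, not isolated) | COc1ccc(C2Oc3cc(OCC=C(C)C)cc(O[Si](C)(C)C(C)(C)C)c3C(=O)C2=O)cc1 | intermediate
11 | 5-(tert-butyldimethylsilyloxy)-3-hydroxy-2-(4-methoxyphenyl)-7-(3-methylbut-2-enyloxy)chromen-4-one | COc1ccc(-c2oc3cc(OCC=C(C)C)cc(O[Si](C)(C)C(C)(C)C)c3c(=O)c2O)cc1 | intermediate
12 | 3,5-dihydroxy-2-(4-methoxyphenyl)-7-(3-methylbut-2-enyloxy)chromen-4-one (no stereocenters) | COc1ccc(-c2oc3cc(OCC=C(C)C)cc(O)c3c(=O)c2O)cc1 | target

## Step count and risks

Total step count: 8. Longest linear sequence: 8 steps (1 to 12).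

**Step 6 (key step).** The carbene may engage the aliphatic aldehyde and expel the aryloxide. This redox fragmentation would lead to an aryl arylacetate and its condensation products. The amine may also enolise the α-aryloxy aldehyde and start an intramolecular aldol onto the aryl aldehyde. The doubly ortho-substituted, electron-rich aryl aldehyde may simply add the carbene too slowly. Fallback: from 8, the two carbonyl carbons are joined reductively instead of by polarity reversal. Samarium diiodide SmI2 (divalent samarium) in THF/t-BuOH at −78 °C should reduce the conjugated aryl aldehyde to its ketyl, which adds to the tethered aldehyde in an intramolecular pinacol coupling. This gives 5-(tert-butyldimethylsilyloxy)-2-(4-methoxyphenyl)-7-(3-methylbut-2-enyloxy)chromane-3,4-diol F1 as a mixture of diastereomers. 2-Iodoxybenzoic acid in DMSO, which oxidises 1,2-diols to 1,2-diones without cleaving the C–C bond, then takes F1 through dione 10 to flavonol 11, where the route is rejoined.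

**Step 5.** The electron-rich benzylic alcohol of 7 may ionise under the acetic acid set free. A mono-oxidised intermediate may close to a lactol and be over-oxidised to a lactone. The α-aryl-α-aryloxy aldehyde of 8 may enolise or hydrate on handling. Fallback: from 7, the two oxidations are separated by chemoselectivity. MnO2 in CH2Cl2 should oxidise only the benzylic alcohol under neutral conditions to 2-(tert-butyldimethylsilyloxy)-6-[2-hydroxy-1-(4-methoxyphenyl)ethoxy]-4-(3-methylbut-2-enyloxy)benzaldehyde F2. A Parikh–Doering oxidation (SO3·pyridine, DMSO, i-Pr2NEt) of the remaining primary alcohol, done immediately before the carbene step, then gives 8.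

**Step 7.** The flavonol enol formed in the flask may be oxidised further by the hypervalent iodine reagent at C2–C3, and the acetic acid set free may loosen the silyl ether. Fallback: from 9, the dehydrogenation is done by base and air instead of an iodine oxidant. K2CO3 in methanol under air should cleave the aryl silyl ether to 3,5-dihydroxy-2-(4-methoxyphenyl)-7-(3-methylbut-2-enyloxy)chroman-4-one F3, whose enediolate is autoxidised to the flavonol. The route is rejoined at 12, and step 8 is no longer needed.

**Step 2.** Alkylation may run on to the bis-ether. The very reactive benzylic bromide may alkylate ring A on carbon. The carbonate may start an aldol closure of the ester α-carbon onto the neighbouring formyl group. Fallback: from 3, a Mitsunobu reaction with methyl 2-hydroxy-2-(4-methoxyphenyl)acetate (PPh3, diisopropyl azodicarboxylate, THF) forms the same O–C bond under neutral conditions, without a phenoxide, and returns to the route at 5. It makes no new compound (F0).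

**Step 1.** Alkylation may spread to an ortho hydroxyl, go twice, or take place on a ring carbon of the ambident phloroglucinol phenoxide. Fallback: from 1, a Mitsunobu reaction with 3-methylbut-2-en-1-ol (PPh3, diisopropyl azodicarboxylate, THF, 0 °C) etherifies the most acidic, non-chelated 4-hydroxyl without a free phenoxide and returns to the route at 3. It makes no new compound (F0).

## Further compounds

F1 | step 6 | 5-(tert-butyldimethylsilyloxy)-2-(4-methoxyphenyl)-7-(3-methylbut-2-enyloxy)chromane-3,4-diol (mixture of racemic diastereomers) | COc1ccc(C2Oc3cc(OCC=C(C)C)cc(O[Si](C)(C)C(C)(C)C)c3C(O)C2O)cc1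
F2 | step 5 | 2-(tert-butyldimethylsilyloxy)-6-[2-hydroxy-1-(4-methoxyphenyl)ethoxy]-4-(3-methylbut-2-enyloxy)benzaldehyde (racemic) | OCC(Oc1cc(OCC=C(C)C)cc(O[Si](C)(C)C(C)(C)C)c1C=O)c1ccc(OC)cc1
F3 | step 7 | 3,5-dihydroxy-2-(4-methoxyphenyl)-7-(3-methylbut-2-enyloxy)chroman-4-one (mixture of racemic diastereomers) | COc1ccc(C2Oc3cc(OCC=C(C)C)cc(O)c3C(=O)C2O)cc1
F0 | step 2 | none | none
F0 | step 1 | none | none
A1 | alternative 1 | 2,6-bis(4-methoxybenzoyloxy)-4-(3-methylbut-2-enyloxy)benzoyl chloride | COc1ccc(C(=O)Oc2cc(OCC=C(C)C)cc(OC(=O)c3ccc(OC)cc3)c2C(Cl)=O)cc1
A2 | alternative 1 | [2-(trimethylsilyl)ethoxy]methylenetriphenylphosphorane | C[Si](C)(C)CCOC=P(c1ccccc1)(c1ccccc1)c1ccccc1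
A3 | alternative 1 | 5-(4-methoxybenzoyloxy)-2-(4-methoxyphenyl)-7-(3-methylbut-2-enyloxy)-3-[2-(trimethylsilyl)ethoxy]chromen-4-one | COc1ccc(C(=O)Oc2cc(OCC=C(C)C)cc3oc(-c4ccc(OC)cc4)c(OCC[Si](C)(C)C)c(=O)c23)cc1
A4 | alternative 2 | 2-(methoxymethoxy)-1-(2,4,6-trifluorophenyl)ethanone | COCOCC(=O)c1c(F)cc(F)cc1F
A5 | alternative 2 | 4-methoxybenzoyl chloride | COc1ccc(C(Cl)=O)cc1
A6 | alternative 2 | 5,7-difluoro-3-(methoxymethoxy)-2-(4-methoxyphenyl)chromen-4-one | COCOc1c(-c2ccc(OC)cc2)oc2cc(F)cc(F)c2c1=O
A7 | alternative 3 | 3,5-bis(benzyloxy)-2-(trimethylsilyl)phenyl trifluoromethanesulfonate | C[Si](C)(C)c1c(OCc2ccccc2)cc(OCc2ccccc2)cc1OS(=O)(=O)C(F)(F)F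
A8 | alternative 3 | 3,5-bis(benzyloxy)benzyne | C1#CC(OCc2ccccc2)=CC(OCc2ccccc2)=C1
A9 | alternative 3 | 3-(4-methoxyphenyl)propiolic acid | COc1ccc(C#CC(=O)O)cc1
A10 | alternative 3 | 5,7-bis(benzyloxy)-2-(4-methoxyphenyl)chromen-4-one | COc1ccc(-c2cc(=O)c3c(OCc4ccccc4)cc(OCc4ccccc4)cc3o2)cc1
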